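**Retrosynthetic overview**
- Target ⇐ 1,2-reduction of an epoxy-enedione anti to the oxirane ⇐ ketal hydrolysis ⇐ hydroxyl-directed asymmetric epoxidation (with acetylation in the flask) of a quinone monoketal ⇐ oxidative dearomatization of a 2-farnesyl-4-methoxy-5-(hydroxymethyl)phenol.
- That phenol ⇐ C1'–C2' bond: (E)-alkenylalane (enyne + AlMe3, Zr-catalysed) added to an o-quinone methide released from a salicyl alcohol (new union step).
- Salicyl alcohol ⇐ hydroquinone + 2 CH2O, then mono-O-methylation.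
- Enyne ⇐ acetylide + homogeranyl iodide ⇐ homogeraniol ⇐ key step: 1,2-shift of the C6 chain from copper to the adjacent carbon (1,2-metalate rearrangement) in the cuprate from homoprenyl bromide and lithiated 2,3-dihydrofuran, then MeI.
- Rings: the six-membered ring is the hydroquinone ring throughout (dearomatized in step 7); the dihydrofuran ring is opened in step 1; the oxirane is the only ring formed (step 8).

Assumption: the sense of induction in step 8 (L-(+)-diisopropyl tartrate written) is taken by analogy with related hydroxymethyl quinone monoketals; if the antipode forms, D-(−)-diisopropyl tartrate is used.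
Numbering: the epoxides are named as 7-oxabicyclo[4.1.0]hept-3-enes (C1 = farnesyl-bearing oxirane carbon, C4 = CH2O-bearing carbon); "farnesyl" = (2E,6E)-3,7,11-trimethyldodeca-2,6,10-trien-1-yl.

**Step 1**
Reactants: 1 5-bromo-2-methylpent-2-ene; 2 2,3-dihydrofuran
Product: 7 (3E)-4,8-dimethylnona-3,7-dien-1-ol (homogeraniol), via alkyllithium 3 (not isolated), via 5-lithio-2,3-dihydrofuran 4 (not isolated), via mixed cuprate 5 (not isolated), via alkenylcopper alkoxide 6 (not isolated)
Conditions: 1, Li, Et2O, 0 °C; 2, t-BuLi, THF, −78 → 0 °C; CuBr·SMe2, Et2O–Me2S, −78 °C → rt; MeI, DMPU, 0 °C → rt; H2O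
Reagents that add atoms: iodomethane, CI
Why: Kocienski 1,2-metalate rearrangement of an α-alkoxyalkenyl cuprate: in 5 the 4-methylpent-3-enyl group shifts from copper to the adjacent ring carbon with inversion while the ring C–O bond breaks, so the chain ends trans to the CH2CH2O arm and methylation of alkenylcopper 6 with retention fixes the E trisubstituted alkene.

**Step 2**
Reactants: 7 (3E)-4,8-dimethylnona-3,7-dien-1-ol
Product: 8 (3E)-1-iodo-4,8-dimethylnona-3,7-diene
Conditions: N-iodosuccinimide, PPh3, CH2Cl2, 0 °C → rt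
Reagents that add atoms: N-iodosuccinimide, O=C1CCC(=O)N1I
Why: Appel-type iodination of a primary alcohol via the alkoxyphosphonium salt (SN2 at CH2), which leaves both alkenes untouched.

**Step 3**
Reactants: 8 (3E)-1-iodo-4,8-dimethylnona-3,7-diene
Product: 9 (5E)-6,10-dimethylundeca-5,9-dien-1-yne
Conditions: LiC≡CH·H2NCH2CH2NH2, DMSO, 10 °C → rt
Reagents that add atoms: lithium acetylide (LiC≡CH, ethylenediamine complex), [Li]C#C
Why: SN2 alkynylation of a primary iodide by lithium acetylide in DMSO, a standard route to 1,5-enynes that does not touch the alkene geometry.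

**Step 4**
Reactants: 10 hydroquinone (benzene-1,4-diol)
Product: 12 2,5-bis(hydroxymethyl)benzene-1,4-diol, via bis(benzodioxaborin) 11 (not isolated)
Conditions: PhB(OH)2 (2.2 equiv), (CH2O)n, EtCO2H (cat.), toluene, reflux (Dean–Stark), N2; then propane-1,3-diol, THF, rt
Reagents that add atoms: formaldehyde (as paraformaldehyde), C=O
Why: Boronic acid-templated ortho-hydroxymethylation (Nagata type): each phenol oxygen, as its phenylboronate half-ester, delivers formaldehyde to its own ortho carbon through a six-membered chelate, the second CH2 enters para to the first because the other ortho site is flanked on both sides, and diol exchange then frees the tetraol.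

**Step 5**
Reactants: 12 2,5-bis(hydroxymethyl)benzene-1,4-diol
Product: 13 2,5-bis(hydroxymethyl)-4-methoxyphenol
Conditions: MeI (0.9 equiv), K2CO3, acetone, N2, rt
Reagents that add atoms: iodomethane, CI
Why: Williamson O-methylation of one of two equivalent phenols (the phenoxide is far more nucleophilic than the benzylic alcohols); the outcome is statistical, and 12 and the dimethyl ether are separated and 12 recycled.

**Step 6**
Reactants: 9 (5E)-6,10-dimethylundeca-5,9-dien-1-yne; 13 2,5-bis(hydroxymethyl)-4-methoxyphenol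
Product: 17 5-(hydroxymethyl)-4-methoxy-2-[(2E,6E)-3,7,11-trimethyldodeca-2,6,10-trien-1-yl]phenol, via alkenylalane 14 (not isolated), via benzodioxaborin 15 (not isolated), via aluminium alkoxide 16 (not isolated)
Conditions: 9, AlMe3 (2 equiv), Cp2ZrCl2 (0.25 equiv), CH2Cl2, 0 °C → rt, then volatiles removed; 13, PhB(OH)2 (1 equiv), 4 Å MS, toluene, rt, then AlMe3 (1 equiv), 0 °C; both combined in toluene, −20 → 40 °C; aq. NH4Cl
Reagents that add atoms: trimethylaluminium, C[Al](C)C
Why: Proposed new method: Negishi Zr-catalysed syn-carboalumination of 9 gives the (E)-alkenylalane 14 (Me and Al cis), and this Lewis-acidic alane is expected to ionise the benzylic C–O bond of the cyclic boronate in 16 (the boron-bound phenol oxygen pushes out an o-quinone methide) and to hand its sp2 carbon to the exocyclic CH2 with retention of the E geometry, re-aromatisation being the driving force and only the salicyl-type CH2O being able to ionise this way; the closest known reactions are the coupling of alkenylalanes with chloromethyl ethers and benzylic halides, the Lewis acid opening of 1,3,2-benzodioxaborins to o-quinone methides and the 1,4-addition of alkenylboronates and alkenyl Grignard reagents to o-quinone methides.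

**Step 7**
Reactants: 17 5-(hydroxymethyl)-4-methoxy-2-farnesylphenol
Product: 18 5-(hydroxymethyl)-4,4-dimethoxy-2-[(2E,6E)-3,7,11-trimethyldodeca-2,6,10-trien-1-yl]cyclohexa-2,5-dien-1-one
Conditions: PhI(OAc)2, MeOH, 0 °C
Reagents that add atoms: methanol, CO
Why: Oxidative dearomatization of a para-methoxyphenol with PhI(OAc)2 in methanol gives the quinone monoketal, which places the free C=O next to the farnesyl-bearing carbon and the ketal next to the CH2OH-bearing carbon.

**Step 8**
Reactants: 18 5-(hydroxymethyl)-4,4-dimethoxy-2-farnesylcyclohexa-2,5-dien-1-one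
Product: 20 [(1R,6S)-5,5-dimethoxy-2-oxo-1-[(2E,6E)-3,7,11-trimethyldodeca-2,6,10-trien-1-yl]-7-oxabicyclo[4.1.0]hept-3-en-4-yl]methyl acetate, via epoxy alcohol 19 (not isolated)
Conditions: Ph3COOH, NaN(SiMe3)2, L-(+)-diisopropyl tartrate, 4 Å MS, toluene, −65 → −40 °C; then Ac2O, DMAP, −40 → 0 °C
Reagents that add atoms: trityl hydroperoxide, OOC(c1ccccc1)(c1ccccc1)c1ccccc1; acetic anhydride, CC(=O)OC(C)=O
Why: Hydroxyl-directed, tartrate-mediated nucleophilic (Weitz–Scheffer type) epoxidation: the sodium alkoxide of the CH2OH binds the tartrate–peroxide aggregate, the peroxide can add only to the unsubstituted β-carbon and closes onto the farnesyl-bearing α-carbon, the tartrate chooses the face and so sets both oxirane centres (1R,6S here, the same spatial arrangement as 1R,6R in the target), and the alkoxide is then acetylated in the flask.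

**Step 9**
Reactants: 20 [(1R,6S)-5,5-dimethoxy-2-oxo-1-farnesyl-7-oxabicyclo[4.1.0]hept-3-en-4-yl]methyl acetate
Product: 21 [(1R,6S)-2,5-dioxo-1-[(2E,6E)-3,7,11-trimethyldodeca-2,6,10-trien-1-yl]-7-oxabicyclo[4.1.0]hept-3-en-4-yl]methyl acetate
Conditions: 48% aq. HF, MeCN, 0 °C
Reagents that add atoms: water, O
Why: Acid-catalysed hydrolysis of the dimethyl ketal to the enedione under cold dilute HF, conditions that the oxirane, the acetate and the trisubstituted alkenes tolerate; no stereocentre is touched.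

**Step 10**
Reactants: 21 [(1R,6S)-2,5-dioxo-1-farnesyl-7-oxabicyclo[4.1.0]hept-3-en-4-yl]methyl acetate
Product: 22 [(1R,5R,6R)-5-hydroxy-2-oxo-1-[(2E,6E)-3,7,11-trimethyldodeca-2,6,10-trien-1-yl]-7-oxabicyclo[4.1.0]hept-3-en-4-yl]methyl acetate
Conditions: NaBH4, CeCl3·7H2O, MeOH, −78 °C
Reagents that add atoms: none
Why: Luche 1,2-reduction: the C2 carbonyl is shielded on both faces by the quaternary C1 (farnesyl CH2 on one face, oxirane oxygen on the other), so hydride goes to C5 and enters anti to the oxirane oxygen, which puts the new OH cis to the epoxide (5R; C6 is now R by rank change only).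

**Compound list**
1 | 5-bromo-2-methylpent-2-ene | CC(C)=CCCBr | starting material
2 | 2,3-dihydrofuran | C1CC=CO1 | starting material
3 | (4-methylpent-3-en-1-yl)lithium | [Li]CCC=C(C)C | intermediate
4 | 5-lithio-2,3-dihydrofuran | [Li]C1=CCCO1 | intermediate
5 | lithium (4,5-dihydrofuran-2-yl)(4-methylpent-3-en-1-yl)cuprate | [Li+].CC(C)=CCC[Cu-]C1=CCCO1 | intermediate
6 | lithium (3Z)-4-cuprio-8-methylnona-3,7-dien-1-olate | [Li+].[O-]CC/C=C(\[Cu])CCC=C(C)C | intermediate
7 | (3E)-4,8-dimethylnona-3,7-dien-1-ol (homogeraniol) | OCC/C=C(\C)CCC=C(C)C | intermediate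
8 | (3E)-1-iodo-4,8-dimethylnona-3,7-diene | ICC/C=C(\C)CCC=C(C)C | intermediate
9 | (5E)-6,10-dimethylundeca-5,9-dien-1-yne | C#CCC/C=C(\C)CCC=C(C)C | intermediate
10 | hydroquinone (benzene-1,4-diol) | Oc1ccc(O)cc1 | starting material
11 | 2,7-diphenyl-4H,9H-benzo[1,2-e:4,5-e']bis([1,3,2]dioxaborinine), the bis(cyclic phenylboronate) of 12 | B1(c2ccccc2)OCc2cc3OB(c4ccccc4)OCc3cc2O1 | intermediate
12 | 2,5-bis(hydroxymethyl)benzene-1,4-diol | OCc1cc(O)c(CO)cc1O | intermediate
13 | 2,5-bis(hydroxymethyl)-4-methoxyphenol | COc1cc(CO)c(O)cc1CO | intermediate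
14 | dimethyl[(1E,5E)-2,6,10-trimethylundeca-1,5,9-trien-1-yl]alane | C[Al](C)/C=C(\C)CC/C=C(\C)CCC=C(C)C | intermediate
15 | (6-methoxy-2-phenyl-4H-1,3,2-benzodioxaborinin-7-yl)methanol | COc1cc2COB(c3ccccc3)Oc2cc1CO | intermediate
16 | dimethylaluminium (6-methoxy-2-phenyl-4H-1,3,2-benzodioxaborinin-7-yl)methoxide | COc1cc2COB(c3ccccc3)Oc2cc1CO[Al](C)C | intermediate
17 | 5-(hydroxymethyl)-4-methoxy-2-[(2E,6E)-3,7,11-trimethyldodeca-2,6,10-trien-1-yl]phenol | COc1cc(C/C=C(\C)CC/C=C(\C)CCC=C(C)C)c(O)cc1CO | intermediate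
18 | 5-(hydroxymethyl)-4,4-dimethoxy-2-[(2E,6E)-3,7,11-trimethyldodeca-2,6,10-trien-1-yl]cyclohexa-2,5-dien-1-one | OCC1=CC(=O)C(C/C=C(\C)CC/C=C(\C)CCC=C(C)C)=CC1(OC)OC | intermediate
19 | (1R,6S)-4-(hydroxymethyl)-5,5-dimethoxy-1-[(2E,6E)-3,7,11-trimethyldodeca-2,6,10-trien-1-yl]-7-oxabicyclo[4.1.0]hept-3-en-2-one | OCC1=CC(=O)[C@]2(C/C=C(\C)CC/C=C(\C)CCC=C(C)C)O[C@@H]2C1(OC)OC | intermediate
20 | [(1R,6S)-5,5-dimethoxy-2-oxo-1-[(2E,6E)-3,7,11-trimethyldodeca-2,6,10-trien-1-yl]-7-oxabicyclo[4.1.0]hept-3-en-4-yl]methyl acetate | CC(=O)OCC1=CC(=O)[C@]2(C/C=C(\C)CC/C=C(\C)CCC=C(C)C)O[C@@H]2C1(OC)OC | intermediate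
21 | [(1R,6S)-2,5-dioxo-1-[(2E,6E)-3,7,11-trimethyldodeca-2,6,10-trien-1-yl]-7-oxabicyclo[4.1.0]hept-3-en-4-yl]methyl acetate | CC(=O)OCC1=CC(=O)[C@]2(C/C=C(\C)CC/C=C(\C)CCC=C(C)C)O[C@@H]2C1=O | intermediate
22 | [(1R,5R,6R)-5-hydroxy-2-oxo-1-[(2E,6E)-3,7,11-trimethyldodeca-2,6,10-trien-1-yl]-7-oxabicyclo[4.1.0]hept-3-en-4-yl]methyl acetate | CC(=O)OCC1=CC(=O)[C@]2(C/C=C(\C)CC/C=C(\C)CCC=C(C)C)O[C@@H]2[C@@H]1O | target

**Totals**
Total step count: 10. Longest linear sequence: 8 (steps 1, 2, 3, 6, 7, 8, 9, 10).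

**Steps most likely to fail**

Step 6 (the new union). Risks are transfer of a methyl instead of the alkenyl group and slow ionisation of the boronate. The fallback uses known chemistry only, sets out from 9 and 13 and comes back at 17. Enyne 9 is carboaluminated as in step 6 and the alane is quenched with I2 to give (1E,5E)-1-iodo-2,6,10-trimethylundeca-1,5,9-triene F1. Phenol 13 is converted with Boc2O and K2CO3 into tert-butyl 2,5-bis(hydroxymethyl)-4-methoxyphenyl carbonate F2. Iodide F1 and t-BuLi (Et2O, −78 °C) give [(1E,5E)-2,6,10-trimethylundeca-1,5,9-trien-1-yl]lithium F3. Carbonate F2 is deprotonated at both CH2OH groups with i-PrMgCl (2 equiv, THF, −78 °C); the ortho benzylic alkoxide takes over the Boc group, the phenoxide expels tert-butyl carbonate to give the o-quinone methide, and F3 adds 1,4 to it (the established Boc-migration route to o-quinone methides with organolithium or Grignard capture), giving 17.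

Step 8. Risks are slow peroxide addition to the α-substituted dienone, insufficient enantioselectivity, and loss in the in-flask acetylation. The fallback sets out from 18 and comes back at 20. Alcohol 18 is acetylated (Ac2O, pyridine) to [6,6-dimethoxy-3-oxo-4-[(2E,6E)-3,7,11-trimethyldodeca-2,6,10-trien-1-yl]cyclohexa-1,4-dien-1-yl]methyl acetate F4. F4 is epoxidised under chiral phase-transfer conditions (t-BuOOH, cat. N-benzylcinchonidinium chloride or its cinchoninium pseudo-enantiomer, aq. NaOH, toluene, 0 °C). The same alkene is the only reactive one, and the face is chosen by the chiral ion pair instead of by the hydroxyl group, giving 20.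

Step 10. Risks are reduction at the wrong carbonyl, 1,4-reduction, and acetate migration to the new alkoxide. The fallback sets out from 19 and comes back at 22. Step 8 is quenched with aq. NH4Cl instead of Ac2O and 19 is isolated. Cold aq. HF in MeCN gives (1R,6S)-4-(hydroxymethyl)-1-[(2E,6E)-3,7,11-trimethyldodeca-2,6,10-trien-1-yl]-7-oxabicyclo[4.1.0]hept-3-ene-2,5-dione F5. Hydroxyl-directed reduction with Me4NBH(OAc)3 (MeCN–AcOH, −30 °C), in which the CH2O-bound borohydride can reach only C5 and enters anti to the oxirane, gives (1R,5R,6R)-5-hydroxy-4-(hydroxymethyl)-1-[(2E,6E)-3,7,11-trimethyldodeca-2,6,10-trien-1-yl]-7-oxabicyclo[4.1.0]hept-3-en-2-one F6. Selective acetylation of the primary alcohol (AcCl, 2,4,6-collidine, CH2Cl2, −78 °C) gives 22.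

**Further compounds**
F1 | step 6 | (1E,5E)-1-iodo-2,6,10-trimethylundeca-1,5,9-triene | I/C=C(\C)CC/C=C(\C)CCC=C(C)C
F2 | step 6 | tert-butyl 2,5-bis(hydroxymethyl)-4-methoxyphenyl carbonate | COc1cc(CO)c(OC(=O)OC(C)(C)C)cc1CO
F3 | step 6 | [(1E,5E)-2,6,10-trimethylundeca-1,5,9-trien-1-yl]lithium | [Li]/C=C(\C)CC/C=C(\C)CCC=C(C)C
F4 | step 8 | [6,6-dimethoxy-3-oxo-4-[(2E,6E)-3,7,11-trimethyldodeca-2,6,10-trien-1-yl]cyclohexa-1,4-dien-1-yl]methyl acetate | CC(=O)OCC1=CC(=O)C(C/C=C(\C)CC/C=C(\C)CCC=C(C)C)=CC1(OC)OC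
F5 | step 10 | (1R,6S)-4-(hydroxymethyl)-1-[(2E,6E)-3,7,11-trimethyldodeca-2,6,10-trien-1-yl]-7-oxabicyclo[4.1.0]hept-3-ene-2,5-dione | OCC1=CC(=O)[C@]2(C/C=C(\C)CC/C=C(\C)CCC=C(C)C)O[C@@H]2C1=O
F6 | step 10 | (1R,5R,6R)-5-hydroxy-4-(hydroxymethyl)-1-[(2E,6E)-3,7,11-trimethyldodeca-2,6,10-trien-1-yl]-7-oxabicyclo[4.1.0]hept-3-en-2-one | OCC1=CC(=O)[C@]2(C/C=C(\C)CC/C=C(\C)CCC=C(C)C)O[C@@H]2[C@@H]1O
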